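All runs stem from a simulated flask on assumed constants, noise included.

I start from the latest readings of the earlier runs. At 4.00 h the ochre run holds J 11.5% and the violet run J 24.7%, each with a scatter of 1 percentage point. Violet has 2.21 times the E of ochre and 2.15 times the J.

| flask | D | Z | E | remark | time |
|---|---|---|---|---|---|
| ochre | 0.050 M (fed, over 20 min) | 0.015 M | 0.34 mol% | run made earlier; the fed solution adds 0.25 times the starting volume |  |
| violet | 0.050 M (fed, over 20 min) | 0.015 M | 0.75 mol% | run made earlier; the fed solution adds 0.25 times the starting volume |  |
| east | 0.050 M (fed, over 20 min) | 0.0150 M | 0.5 mol% | the fed solution adds 0.25 times the starting volume | 5.0 h |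
| west | 0.050 M (fed, over 10 min) | 0.0150 M | 0.5 mol% | the fed solution adds 0.25 times the starting volume | 5.0 h |

| run | time / h | J / % | D / % |
|---|---|---|---|
| ochre | 0.333 | 1.1 | 98.5 |
| ochre | 0.667 | 3.3 | 96.7 |
| ochre | 1.00 | 4.1 | 96.5 |
| ochre | 2.00 | 8.1 | 93.3 |
| ochre | 4.00 | 11.5 | 86.6 |
| violet | 0.333 | 1.7 | 98.7 |
| violet | 1.00 | 6.0 | 94.0 |
| violet | 2.00 | 13.8 | 86.9 |
| violet | 3.00 | 21.8 | 81.3 |
| violet | 4.00 | 24.7 | 74.6 |

(each reading ± 1 percentage point)

- every charge counts on the volume at the start, and the solution that is fed holds the whole dose
- the average divides the monomer in chains by the number of chains begun, living and dead together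
- the earlier runs do not show the number of chains; that part of a forecast is a guess

1. which of the two ends with the longer chains by the average number of monomer units in a chain (chains begun, living or dead) ("neither" if they lie within 10%) (east / west / neither)
2. average number of monomer units in a chain (chains begun, living or dead) at the end, east
3. average number of monomer units in a chain (chains begun, living or dead) at the end, west

So I let D lose the same fraction each hour, with that fraction in step with the E loading. This is a pseudo-first-order fall of cD. I take the logarithm of charged D over D left, with D left read as the charge minus J. Then I divide by the loading and by the time since mid-feed, when the dose has on average arrived. Ochre reads 9.37 h⁻¹ and violet 9.87 h⁻¹. The mean is 9.62 h⁻¹. Call it the loading clock: the logarithm of charged D over D left, per unit of E loading, per hour.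

Two chemists dispute east and west. The first says each E begins one chain, so length is the J share over the loading. The feed, he says, counts little, since 20 min is shorter than the 5.0 h run. The clock gives him J 20.7% in east and 21.1% in west. The lengths are then 41.5 and 42.1, a gap of 1.53%, inside the margin of 10%.

The second says E waits for D, and waiting E may be lost. East's feed lasts twice as long, so east should begin fewer chains and end longer. She needs a gap beyond 10%, but the runs show no chain count. Her loss is a guess, and so is his count.

The forecast sides with the first: neither, with 41 for east and 42 for west, on the words “I assume one chain per E”.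

The flask gives neither, with 41.7 for east and 42.2 for west.

    D + E → X + J (k = 4.70 L mol⁻¹ min⁻¹)
    D + X → J + X, rate k2*[X]*[D] (k = 5.80 L mol⁻¹ min⁻¹)
    X + Z → L (k = 0.230 L mol⁻¹ min⁻¹)
    E → G (k = 0.00260 min⁻¹)

The second view has its ground in G. At 5.00 h east holds 6.32 × 10⁻⁶ M of it, more than west's 4.77 × 10⁻⁶ M. But X and L together stand at 1.94 × 10⁻⁴ M in east, well above that G. In east the dosing makes no difference to the length. The clock gave east J 20.7%, and east holds 20.2%. For a neighbour of east with 2 mol% of E, the clock gives J 60.5% and length 30.2. That neighbour holds J 59.5%, and its length is 30.7.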